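At the last reading of the amber run, 10.0 min after the start, E was still rising, and I wanted to know how much it had yet to give. I put that question to the rate alone, in M/min, so that flasks of different charge could be compared.

| flask | D | Q | remark | time |
|---|---|---|---|---|
| teal | 0.52 M | 0.72 M | run made earlier |  |
| amber | 1.7 M | 0.72 M | run made earlier |  |
| Sunday's | 0.40 M | 0.720 M |  | 20 min |
| Saturday's | 1.5 M | 0.720 M |  | 60 min |

| run | time / min | E / % | D / % |
|---|---|---|---|
| teal | 2.50 | 22.0 | 33.6 |
| teal | 5.00 | 37.9 | 14.0 |
| teal | 8.00 | 47.5 | 4.0 |
| teal | 10.0 | 53.1 | 1.7 |
| amber | 0.833 | 3.2 | 73.0 |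
| amber | 2.00 | 10.7 | 43.7 |
| amber | 4.00 | 13.9 | 19.3 |
| amber | 10.0 | 18.3 | 1.1 |

(standard deviation of a reading: 1 percentage point)

* the winner by amount of E, in percent of the D charged; "neither" if no more than 2 percentage points parts them (Sunday's / Saturday's / neither)
* how much E is there at the end, in percent of the D charged: Sunday's
* how much E is there at the end, in percent of the D charged: Saturday's



Amber made E at a mean 0.0272 M/min between 2.00 min and 4.00 min, but at 0.0125 M/min between 4.00 min and 10.0 min, so it slowed by a factor 2.18. Letting each mean stand for the rate at mid-interval, the rate halved every 3.55 min, and on the later interval that shortcut errs by about 5.82%.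

Yet at 10.0 min amber held 80.6% of its D charge as neither D nor E, more than as E, so a shortage of that material was not what slowed E. I therefore took Q, which amber and teal were charged with equally, as the limiting reagent.

A rate that keeps halving adds up to the present rate times the halving time over ln(2). Amber's rate at 10.0 min was about 0.00694 M/min, which leaves 0.0356 M to come. Added to the E already read, that gives 0.347 M: my estimate of the ceiling, the cE at which a flask with this Q charge levels off. Teal, with a third of amber's D, reckoned the same way from its own late rate, gives 0.338 M, a difference smaller than the 0.0170 M one amber reading carries.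

So I expected 23.1% from Saturday's. I put Sunday's between teal's 53.1% and its own ceiling of 86.7%, above Saturday's. The forecast named Sunday's, with 74% there and 30% for Saturday's, higher than my figure, noting that “The late E rates are similar in absolute terms”. The flask gave Sunday's as winner, with 74.1% against 23.3%.

    D → X (k = 0.00680 /s)
    Q + X ⇌ J (K = 1.30 /M, k = 0.150 /M/s)
    Q + J → E (k = 0.0270 /M/s)

Saturday's 23.3% stood beside my 23.1%, with 1.2% of its Q left. Sunday's, at 74.1%, stood below the 86.7% I had reckoned for it, and at 200 min it held 87.3%, above that estimate. A neighbour of Sunday's is charged with 1.6 M of D, and my estimated ceiling comes to 21.7% of that charge. At 20.0 min it held 20.6% as E, with 77.0% standing as X and 3.2% of its Q left.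

(The readings come from a simulation for an exercise, noise included.)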